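## Structural features

The target is a flavone: a chromen-4-one (benzo ring A fused to pyranone ring C) with a phenyl ring B on C2, a methoxy group on C5, a free hydroxyl on C7 and, on C8, the C2' carbon of an N-methylpiperidine. C2' is the only stereocenter (R); it is benzylic, bears the nitrogen and has no stereogenic neighbour, so the problem is one of absolute control. Ring A is a phloroglucinol-type ring in which only C6 carries hydrogen, and the aminoalkyl group on C8 lies between the oxygen-bearing carbons C7 and C8a. The fragile elements are:

- the benzylic C2'–N bond ortho to phenolic oxygen, a Mannich-base array that can ionize reversibly and so racemize or migrate when the phenol is free and the medium is hot;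
- the basic, oxidizable tertiary amine;
- the electron-rich ring A, open to over-substitution and ipso attack;
- the C5 methyl ether peri to the carbonyl, which strong Lewis acids would cleave.

The real difficulty is to graft ring C onto the crowded ring A in the right orientation (carbonyl next to C5–OMe, O1 next to C8) while C2' stays intact and the two oxygens flanking C8 are told apart. The key step uses the fact that O1 and C4 sit on the adjacent ring A carbons C8a and C4a: these can be the termini of an aryne, whose unequal neighbours (C5–OMe and the C8 alkyl group) decide where oxygen and where the acyl carbon end up.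

## Logic of the disconnections

**24 ⇒ 23.** The O–CH2 acetal bond on the C7 oxygen is cut. A free C7 phenol would add to an aryne and would make the neighbouring benzylic amine labile, so it stays masked to the end. Nothing is gained in skeleton, but the key step becomes possible. The forward step must free the phenol with mild acid that spares the C5 methyl ether and does not heat the ortho-hydroxybenzylic ammonium ion.

**23 ⇒ 19 + 20 (through 22 and 21).** Three bonds of ring C are cut: O1–C2, C4–C4a and O1–C8a. Both ring C attachments to ring A are removed at once, and the whole C2–C3–C4–phenyl unit comes from one commercial acid. The forward step must add the carboxylate oxygen at C8a and not C4a, transfer the acyl group to C4a before the aryl anion is protonated, and close ring C in the 6-endo sense. Acid 20 is used in excess so that the nitrogen stays protonated.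

**19 ⇒ 18 ⇒ 14 (through 17, 16 and 15).** The acetal O–C bond is cut first, then the O–S bond at C8a and the C4a–Si bond. Silicon is traced back to a silyl ether on the C8a oxygen and C4a to a C–I bond, so the iodine alone dictates where SiMe3 and OTf go. The native C8a oxygen of the resorcinol becomes the leaving group, and the two oxygens flanking C8 are differentiated by which one is ortho to iodine. The forward step needs fast iodine–lithium exchange, O→C silyl migration only from the adjacent oxygen, and sulfonylation of a doubly flanked phenoxide.

**14 ⇒ 13.** The C4a–I bond is cut. The two free positions of 13 are equivalent, so no regiochemistry is at stake. The forward step must stop after one iodination and must not oxidize nitrogen.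

**13 ⇒ 12 ⇒ 10 (through 11).** Two acetal O–C bonds, then N–CH3 and N–S are cut. Nitrogen is methylated while both phenols are still masked, so formaldehyde meets no free phloroglucinol ring. The forward N–S cleavage must leave the acetals in place, and the later acetal removal must be run on the protonated amine.

**10 ⇒ 6 + 7 (through 9 and 8).** C2'–C3' and N–C6' are cut. The piperidine and its only stereocenter come from a four-carbon chain and a sulfinimine. The forward addition must be face-selective on a doubly ortho-substituted aldimine and be followed by 6-exo ring closure.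

**6 ⇒ 4 + 5; 4 ⇒ 2 (through 3) ⇒ 1.** The C=N bond, then the aryl–CHO bond and two O–CH2 bonds are cut. This leads to a symmetrical, commercial resorcinol and a commercial auxiliary. The forward lithiation must occur between the two acetal oxygens and not next to the methoxy group.

Structures 19 and 23 were compared atom by atom with 24 (triflate on C8a, SiMe3 on C4a, acetal on the C7 oxygen, R at C2') and needed no correction.

## Other disconnections considered

**Alternative 1:** The cut runs through ring A: C7–C8, C4a–C8a and C6–C7 are disconnected, so ring A is assembled from 3-methoxycyclobut-2-en-1-one A1 and the siloxyalkyne tert-butyl (2R)-2-[2-(triisopropylsilyloxy)ethynyl]piperidine-1-carboxylate A2, which already carries the piperidine. Forward, heating would open A1 to a vinylketene; [2+2] addition to A2, four-electron ring opening and six-electron electrocyclization would give phenol A3 with the C7 hydroxyl free and the C8a oxygen silylated.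

- In favour: every ring A substituent is placed by the mechanism and the stereocenter comes from the chiral pool without an auxiliary. The two oxygens flanking C8 also emerge already differentiated; on this point it is better than the chosen plan, which must strip and re-install acetals to tell them apart.
- Against: A2 needs the less common (R) pipecolate series and an ynolate homologation next to an epimerizable α-amino center. The thermal cascade must tolerate a branched alkyne substituent, and the carbamate must later become N-methyl. Ring C is still entirely missing, so an acylation at C4a (in competition with C6) and a flavone closure must follow.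
- Comparison: structurally it builds ring A, which the chosen plan buys. Mechanistically it is pericyclic and free of the aryne orientation question, but it moves the regiochemical question to the later acylation. In step count it should be longer than the eleven steps planned here.

**Alternative 2:** The cut lies inside the piperidine: C2'–C3' and N–C6'. Forward, Grignard reagent 8 adds to sulfinimine 6 and LiN(SiMe3)2 closes the ring to the N-sulfinylpiperidine A4. This is not a rival: A4 is identical with 10, and the step is already steps 3 and 4 of the chosen route.

- In favour: one flask sets C2' and the ring from a symmetrical ring A with an inexpensive auxiliary. For the stereocenter it is better than the aryne step, which creates none.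
- Against, as the sole organizing idea: it leaves ring C to classical chemistry on diol 13 (Friedel–Crafts acetylation, acyl transfer, acid cyclodehydration). That exposes a free ortho-hydroxybenzylic amine to hot acid and base, where reversible C–N ionization can erode the configuration.
- Comparison: on 13 the classical sequence would give a single regioisomer, because the two free positions are equivalent, and would be about two steps shorter than steps 7 to 11. In step economy it is therefore the better. The chosen plan accepts the extra steps to form ring C under fluoride conditions with the C7 oxygen masked.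

**Alternative 3:** The cut removes C2–phenyl, C2–C3 and O1–C2, leaving the acetophenone A5, bromobenzene A6 and carbon monoxide A7. Forward, zerovalent palladium (from Pd(OAc)2 and a bisphosphine) would insert into A6 and take up A7; the benzoylpalladium species would acylate the C8a phenol of A5, base would move the benzoyl group to the acetyl carbon, and cyclodehydration would give flavone A8.

- In favour: three bonds and ring C form in one operation from feedstock partners, and no silyl triflate is needed. Ring C regiochemistry is fixed beforehand by the position of the acetyl group; here it is better than the chosen plan, whose main uncertainty is the orientation of the aryne addition.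
- Against: A5 has two phenols, so the C7 hydroxyl would also be benzoylated and need later cleavage. The conditions are hot, strongly basic and under pressure. A5 itself requires acetylation of an acid-sensitive carbamate-protected aminoresorcinol. The carbamate must be exchanged for N-methyl after ring C is in place, when the flavone carbonyl rules out hydride reduction.
- Comparison: both plans build ring C last on the intact ring A–piperidine and both pass through an acyl shift from oxygen to carbon. The alternative brings in the phenyl and C2–C3 as separate pieces; the chosen plan brings them as one acid. Step counts after the piperidine are roughly equal.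

Key step: step 10

Remark on the chemistry: C2' is R in the target, and the priorities N > aryl carbon > ring CH2 > H hold from 9 to 24, so the descriptor does not change along the route; acidic steps are worked up to the free base.

## Route

Step 1
Reactants: 1 5-methoxyresorcinol
Product: 2 1-methoxy-3,5-bis(methoxymethoxy)benzene
Conditions: MOMCl (2.5 equiv), iPr2NEt, CH2Cl2, 0 °C → rt
Reagents that add atoms: chloromethyl methyl ether, COCCl
Why: Base-mediated O-alkylation of both phenols gives the bis-acetal, which protects the oxygens and supplies the directing groups for step 2.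

Step 2
Reactants: 2 1-methoxy-3,5-bis(methoxymethoxy)benzene
Product: 4 4-methoxy-2,6-bis(methoxymethoxy)benzaldehyde, via aryllithium 3 (not isolated)
Conditions: n-BuLi, TMEDA, THF, 0 °C; DMF, 0 °C → rt; aq. NH4Cl
Reagents that add atoms: N,N-dimethylformamide, CN(C)C=O
Why: Directed ortho-metalation: the position between the two chelating acetal oxygens is doubly activated and should be lithiated in preference to the positions next to the weaker methoxy director; formylation by DMF follows.

Step 3
Reactants: 4 4-methoxy-2,6-bis(methoxymethoxy)benzaldehyde; 5 (S)-tert-butanesulfinamide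
Product: 6 (S,E)-N-[4-methoxy-2,6-bis(methoxymethoxy)benzylidene]-2-methylpropane-2-sulfinamide
Conditions: Ti(OEt)4 (2 equiv), THF, 55 °C
Reagents that add atoms: none
Why: Lewis-acid-mediated condensation with water scavenging gives the E-sulfinimine; sulfur is not involved in bond changes and keeps its S configuration.

Step 4
Reactants: 6 (S,E)-N-[4-methoxy-2,6-bis(methoxymethoxy)benzylidene]-2-methylpropane-2-sulfinamide; 7 1-bromo-4-chlorobutane
Product: 10 (2R)-2-[4-methoxy-2,6-bis(methoxymethoxy)phenyl]-1-[(S)-tert-butylsulfinyl]piperidine, via Grignard reagent 8 (not isolated), via chloroalkyl sulfinamide 9 (not isolated)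
Conditions: 7, Mg, Et2O, rt (→ 8); 6, CH2Cl2, −78 → −40 °C; then LiN(SiMe3)2, THF, −40 °C → rt
Reagents that add atoms: none
Why: Magnesium inserts into C–Br and leaves C–Cl; in the non-coordinating solvent the sulfinimine 1,2-addition should pass through a six-membered magnesium–sulfinyl-oxygen chair with the tert-butyl group equatorial, which for the S auxiliary delivers the alkyl group to the Re face of the E-aldimine and sets C2' as R. The metalated sulfinamide nitrogen then displaces the primary chloride by 6-exo-tet N-alkylation to close the piperidine.

Step 5
Reactants: 10 (2R)-2-[4-methoxy-2,6-bis(methoxymethoxy)phenyl]-1-[(S)-tert-butylsulfinyl]piperidine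
Product: 12 (2R)-2-[4-methoxy-2,6-bis(methoxymethoxy)phenyl]-1-methylpiperidine, via secondary amine 11 (not isolated)
Conditions: HCl (4 M in dioxane, 2.2 equiv), MeOH, 0 °C, 20 min; then NaOAc, aq. CH2O, 2-picoline–borane, 0 °C → rt
Reagents that add atoms: formaldehyde, C=O
Why: Acidic methanolysis of the N–S bond is fast at 0 °C, where aryl acetals should survive; buffered reductive amination then methylates nitrogen while both phenols are still masked, so formaldehyde cannot attack ring A. C2' is not touched.

Step 6
Reactants: 12 (2R)-2-[4-methoxy-2,6-bis(methoxymethoxy)phenyl]-1-methylpiperidine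
Product: 13 5-methoxy-2-[(2R)-1-methylpiperidin-2-yl]benzene-1,3-diol
Conditions: 3 M aq. HCl–MeOH, 40 °C; cold aq. NaHCO3
Reagents that add atoms: none
Why: Acid-catalysed acetal cleavage (transacetalization to dimethoxymethane); the amine is protonated throughout, which blocks retro-Mannich loss of the piperidine, and the moderate temperature limits ionization of the benzylic C–N bond.

Step 7
Reactants: 13 5-methoxy-2-[(2R)-1-methylpiperidin-2-yl]benzene-1,3-diol
Product: 14 4-iodo-5-methoxy-2-[(2R)-1-methylpiperidin-2-yl]benzene-1,3-diol
Conditions: NIS (1.0 equiv), CF3CO2H (1.1 equiv), MeCN, −30 → 0 °C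
Reagents that add atoms: N-iodosuccinimide, O=C1CCC(=O)N1I
Why: Electrophilic aromatic iodination; the two free ring positions are equivalent by rotation about the aryl–C2' bond, so only one mono-iodide can form, and exact stoichiometry at low temperature limits a second iodination. The ammonium form protects nitrogen from oxidation and the aminoalkyl carbon from ipso attack.

Step 8
Reactants: 14 4-iodo-5-methoxy-2-[(2R)-1-methylpiperidin-2-yl]benzene-1,3-diol
Product: 18 5-hydroxy-3-methoxy-6-[(2R)-1-methylpiperidin-2-yl]-2-(trimethylsilyl)phenyl trifluoromethanesulfonate, via bis(silyl) ether 15 (not isolated), via C-silyl lithium phenoxide 16 (not isolated), via O-silyl triflate 17 (not isolated)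
Conditions: HN(SiMe3)2, THF, 65 °C, then evaporation; n-BuLi, THF, −78 °C; PhNTf2, −78 °C → rt; aq. NaHCO3–MeOH
Reagents that add atoms: hexamethyldisilazane, C[Si](C)(C)N[Si](C)(C)C; N-phenylbis(trifluoromethanesulfonimide), O=S(=O)(N(c1ccccc1)S(=O)(=O)C(F)(F)F)C(F)(F)F
Why: Iodine–lithium exchange gives an aryllithium that takes the silyl group from the adjacent oxygen only (1,3 retro-Brook shift); the other silyl ether is not ortho to lithium and stays. The released phenoxide is sulfonylated, and the remaining labile aryl silyl ether is hydrolysed on work-up, which leaves the two oxygens differentiated.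

Step 9
Reactants: 18 5-hydroxy-3-methoxy-6-[(2R)-1-methylpiperidin-2-yl]-2-(trimethylsilyl)phenyl trifluoromethanesulfonate
Product: 19 3-methoxy-5-(methoxymethoxy)-6-[(2R)-1-methylpiperidin-2-yl]-2-(trimethylsilyl)phenyl trifluoromethanesulfonate
Conditions: MOMCl (1.2 equiv), iPr2NEt, CH2Cl2, 0 °C → rt
Reagents that add atoms: chloromethyl methyl ether, COCCl
Why: O-alkylation of the one free phenol under fluoride-free amine base, to which the triflate and the C–Si bond are inert; any N-methoxymethyl ammonium salt formed at the hindered tertiary amine is itself an acetal donor and should pass the group on to the phenoxide.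

Step 10
Reactants: 19 3-methoxy-5-(methoxymethoxy)-6-[(2R)-1-methylpiperidin-2-yl]-2-(trimethylsilyl)phenyl trifluoromethanesulfonate; 20 3-phenylprop-2-ynoic acid
Product: 23 (R)-5-methoxy-7-(methoxymethoxy)-8-(1-methylpiperidin-2-yl)-2-phenyl-4H-chromen-4-one, via aryne 21 (not isolated), via hydroxyaryl ynone 22 (not isolated)
Conditions: 20 (2.5 equiv), CsF (6 equiv), THF, sealed tube, 110 °C
Reagents that add atoms: none
Why: Fluoride attacks the C4a silyl group and the C8a triflate leaves, giving aryne 21; the carboxylate of 20 adds through oxygen to C8a, the C4a aryl anion attacks the ester carbonyl through a four-membered transition state and opens to the C8a phenoxide of ynone 22 (net insertion into the C–O bond of the acid), and this phenoxide adds to the alkyne β-carbon to close ring C. The closest known reaction type is the fluoride-induced insertion of arynes from ortho-silylaryl triflates into carboxylic acids to give ortho-hydroxyaryl ketones, joined to the base-mediated cyclization of ortho-hydroxyaryl ynones to flavones. Ring C closes by 6-endo-dig oxa-Michael addition, favoured over 5-exo-dig closure because only attack at the β-carbon is conjugate. No stereocenter is formed, and C2' has no acidic hydrogen under these conditions, so its R configuration should be carried through. The step needs C–O bond formation at C8a: the inductively withdrawing C5 methoxy group distorts the aryne so that C8a is the electrophilic terminus and the developing charge sits at C4a next to oxygen, while the branched C8 substituent opposes this sterically and is the chief uncertainty. It also needs acyl transfer to outrun protonation of the aryl anion, which the intramolecular pathway and the elevated temperature favour. The excess acid keeps the tertiary amine protonated, and intramolecular N-arylation would need a four-membered ring, so nitrogen should not compete for the aryne.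

Step 11
Reactants: 23 (R)-5-methoxy-7-(methoxymethoxy)-8-(1-methylpiperidin-2-yl)-2-phenyl-4H-chromen-4-one
Product: 24 7-hydroxy-5-methoxy-8-[(2R)-1-methylpiperidin-2-yl]-2-phenyl-4H-chromen-4-one
Conditions: HCl (1.25 M in MeOH), rt; aq. NaHCO3
Reagents that add atoms: none
Why: Mild acid-catalysed acetal cleavage frees the C7 phenol; the C5 methyl ether and the flavone are inert, and room temperature avoids ionization of the now ortho-hydroxybenzylic ammonium center.

## Compound list

1 | 5-methoxyresorcinol | COc1cc(O)cc(O)c1 | starting material
2 | 1-methoxy-3,5-bis(methoxymethoxy)benzene | COCOc1cc(OC)cc(OCOC)c1 | intermediate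
3 | [4-methoxy-2,6-bis(methoxymethoxy)phenyl]lithium | COCOc1cc(OC)cc(OCOC)c1[Li] | intermediate (not isolated)
4 | 4-methoxy-2,6-bis(methoxymethoxy)benzaldehyde | COCOc1cc(OC)cc(OCOC)c1C=O | intermediate
5 | (S)-tert-butanesulfinamide | CC(C)(C)[S@](=O)N | starting material
6 | (S,E)-N-[4-methoxy-2,6-bis(methoxymethoxy)benzylidene]-2-methylpropane-2-sulfinamide | COCOc1cc(OC)cc(OCOC)c1/C=N/[S@@](=O)C(C)(C)C | intermediate
7 | 1-bromo-4-chlorobutane | ClCCCCBr | starting material
8 | 4-chlorobutylmagnesium bromide | ClCCCC[Mg]Br | intermediate (not isolated)
9 | (S)-N-[(1R)-5-chloro-1-[4-methoxy-2,6-bis(methoxymethoxy)phenyl]pentyl]-2-methylpropane-2-sulfinamide (as its N-metal salt) | COCOc1cc(OC)cc(OCOC)c1[C@@H](CCCCCl)N[S@@](=O)C(C)(C)C | intermediate (not isolated)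
10 | (2R)-2-[4-methoxy-2,6-bis(methoxymethoxy)phenyl]-1-[(S)-tert-butylsulfinyl]piperidine | COCOc1cc(OC)cc(OCOC)c1[C@H]2CCCCN2[S@@](=O)C(C)(C)C | intermediate
11 | (2R)-2-[4-methoxy-2,6-bis(methoxymethoxy)phenyl]piperidine (as hydrochloride) | COCOc1cc(OC)cc(OCOC)c1[C@H]2CCCCN2 | intermediate (not isolated)
12 | (2R)-2-[4-methoxy-2,6-bis(methoxymethoxy)phenyl]-1-methylpiperidine | COCOc1cc(OC)cc(OCOC)c1[C@H]2CCCCN2C | intermediate
13 | 5-methoxy-2-[(2R)-1-methylpiperidin-2-yl]benzene-1,3-diol | COc1cc(O)c([C@H]2CCCCN2C)c(O)c1 | intermediate
14 | 4-iodo-5-methoxy-2-[(2R)-1-methylpiperidin-2-yl]benzene-1,3-diol | COc1cc(O)c([C@H]2CCCCN2C)c(O)c1I | intermediate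
15 | (2R)-2-[3-iodo-4-methoxy-2,6-bis(trimethylsilyloxy)phenyl]-1-methylpiperidine | COc1cc(O[Si](C)(C)C)c([C@H]2CCCCN2C)c(O[Si](C)(C)C)c1I | intermediate (not isolated)
16 | lithium 3-methoxy-6-[(2R)-1-methylpiperidin-2-yl]-2-(trimethylsilyl)-5-(trimethylsilyloxy)phenolate | COc1cc(O[Si](C)(C)C)c([C@H]2CCCCN2C)c(O[Li])c1[Si](C)(C)C | intermediate (not isolated)
17 | 3-methoxy-6-[(2R)-1-methylpiperidin-2-yl]-2-(trimethylsilyl)-5-(trimethylsilyloxy)phenyl trifluoromethanesulfonate | COc1cc(O[Si](C)(C)C)c([C@H]2CCCCN2C)c(OS(=O)(=O)C(F)(F)F)c1[Si](C)(C)C | intermediate (not isolated)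
18 | 5-hydroxy-3-methoxy-6-[(2R)-1-methylpiperidin-2-yl]-2-(trimethylsilyl)phenyl trifluoromethanesulfonate | COc1cc(O)c([C@H]2CCCCN2C)c(OS(=O)(=O)C(F)(F)F)c1[Si](C)(C)C | intermediate
19 | 3-methoxy-5-(methoxymethoxy)-6-[(2R)-1-methylpiperidin-2-yl]-2-(trimethylsilyl)phenyl trifluoromethanesulfonate | COCOc1cc(OC)c([Si](C)(C)C)c(OS(=O)(=O)C(F)(F)F)c1[C@H]2CCCCN2C | intermediate
20 | 3-phenylprop-2-ynoic acid | OC(=O)C#Cc1ccccc1 | starting material
21 | (2R)-2-[2,3-didehydro-4-methoxy-6-(methoxymethoxy)phenyl]-1-methylpiperidine (aryne) | COCOC1=C([C@H]2CCCCN2C)C#CC(OC)=C1 | intermediate (not isolated)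
22 | 1-[2-hydroxy-6-methoxy-4-(methoxymethoxy)-3-[(2R)-1-methylpiperidin-2-yl]phenyl]-3-phenylprop-2-yn-1-one | COCOc1cc(OC)c(C(=O)C#Cc2ccccc2)c(O)c1[C@H]3CCCCN3C | intermediate (not isolated)
23 | (R)-5-methoxy-7-(methoxymethoxy)-8-(1-methylpiperidin-2-yl)-2-phenyl-4H-chromen-4-one | COCOc1cc(OC)c2c(=O)cc(-c3ccccc3)oc2c1[C@H]4CCCCN4C | intermediate
24 | 7-hydroxy-5-methoxy-8-[(2R)-1-methylpiperidin-2-yl]-2-phenyl-4H-chromen-4-one | COc1cc(O)c([C@H]2CCCCN2C)c2oc(-c3ccccc3)cc(=O)c12 | target

## Step count and least certain steps

Total step count: 11. Longest linear sequence: 11 steps (1 to 24); 5, 7 and 20 are purchased.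

**Step 10 (key step).** Several processes could divert it:

- carboxylate addition at C4a instead of C8a, because the branched C8 substituent shields C8a;
- protonation of the C4a aryl anion before acyl transfer, which would stop at an aryl ester;
- capture of the aryne by the nitrogen of a second molecule if the amine is not fully protonated;
- decarboxylation of the propiolate at the temperature needed;
- reversible C–N ionization at the transient C8a phenoxide ortho to the benzylic ammonium, which would erode the configuration.

Fallback, classical ring C, setting out from 13 and returning at 24. Friedel–Crafts acetylation (Ac2O, BF3·OEt2, 60 °C, then aqueous methanol) should give the single C-acetyl isomer 1-[2,4-dihydroxy-6-methoxy-3-[(2R)-1-methylpiperidin-2-yl]phenyl]ethan-1-one F1, since the two free positions of 13 are equivalent. The polyanion of F1 (LiN(SiMe3)2, THF, −78 °C) is C-benzoylated with benzoyl chloride to the diketone 1-[2,4-dihydroxy-6-methoxy-3-[(2R)-1-methylpiperidin-2-yl]phenyl]-3-phenylpropane-1,3-dione F2. Warm acetic acid with catalytic H2SO4 cyclodehydrates F2 to 24.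

**Step 4.** Facial selectivity could be poor or reversed if the ortho acetal oxygens chelate magnesium or if ether solvent opens the transition state. Addition to the doubly ortho-substituted aldimine could be slow, and the ring closure sluggish.

Fallback with reversed polarity, setting out from 3 and returning at 12. Aryllithium 3 is transmetalated with MgBr2·OEt2 to [4-methoxy-2,6-bis(methoxymethoxy)phenyl]magnesium bromide F3. This is added in toluene at −78 °C to (R,E)-N-(5-chloropentylidene)-2-methylpropane-2-sulfinamide F4, made from purchased 5-chloropentanal and (R)-tert-butanesulfinamide with CuSO4. The same chelated chair now delivers the aryl group to the Si face of an unhindered aliphatic aldimine, which corresponds to R at carbon, giving the open-chain adduct (R)-N-[(1R)-5-chloro-1-[4-methoxy-2,6-bis(methoxymethoxy)phenyl]pentyl]-2-methylpropane-2-sulfinamide F5. LiN(SiMe3)2 closes it to (2R)-2-[4-methoxy-2,6-bis(methoxymethoxy)phenyl]-1-[(R)-tert-butylsulfinyl]piperidine F6, which takes the place of 10 in step 5.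

**Step 8.** Butyllithium could attack the silyl ethers in competition with the exchange, and sulfonylation of the phenoxide flanked by SiMe3 and the piperidinyl carbon could stall.

Fallback that separates the organolithium stage from the sulfonylation, setting out from 14 and returning at 19 (18 and step 9 are bypassed; step count unchanged). After the exchange and silyl shift, 16 is quenched with aqueous methanol to 5-methoxy-2-[(2R)-1-methylpiperidin-2-yl]-4-(trimethylsilyl)benzene-1,3-diol F7. MOMCl and iPr2NEt should alkylate the less hindered C7 hydroxyl to give 3-methoxy-5-(methoxymethoxy)-6-[(2R)-1-methylpiperidin-2-yl]-2-(trimethylsilyl)phenol F8. The remaining hindered phenol is then sulfonylated in its own flask with KN(SiMe3)2 and Tf2O at −78 °C to give 19.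

**Step 7.** A second iodination, oxidation at nitrogen or acid-promoted loss of iodine could lower the amount of mono-iodide.

Fallback by directed metalation, setting out from 12 and returning at 14 (step count unchanged). n-BuLi and TMEDA in THF at 0 °C lithiate 12 once, between an acetal oxygen and the methoxy group, to [6-methoxy-2,4-bis(methoxymethoxy)-3-[(2R)-1-methylpiperidin-2-yl]phenyl]lithium F9. Iodine gives (2R)-2-[3-iodo-4-methoxy-2,6-bis(methoxymethoxy)phenyl]-1-methylpiperidine F10. Acetal cleavage as in step 6 gives 14. Mono-substitution is secured because the monolithio species is not metalated again.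

**Step 5.** Partial loss of the acetals during N–S cleavage would expose ring A to formaldehyde (hydroxymethylation, methylene bridging).

Fallback without formaldehyde, setting out from 10 and returning at 13 (one step longer). HCl in methanol at 40 °C removes the sulfinyl group and both acetals to give 5-methoxy-2-[(2R)-piperidin-2-yl]benzene-1,3-diol F11. Boc2O with NaHCO3 acylates nitrogen selectively to tert-butyl (2R)-2-(2,6-dihydroxy-4-methoxyphenyl)piperidine-1-carboxylate F12. LiAlH4 in refluxing THF reduces the carbamate to N-methyl, giving 13.

## Further compounds

F1 | step 10 | 1-[2,4-dihydroxy-6-methoxy-3-[(2R)-1-methylpiperidin-2-yl]phenyl]ethan-1-one | COc1cc(O)c([C@H]2CCCCN2C)c(O)c1C(C)=O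
F2 | step 10 | 1-[2,4-dihydroxy-6-methoxy-3-[(2R)-1-methylpiperidin-2-yl]phenyl]-3-phenylpropane-1,3-dione | COc1cc(O)c([C@H]2CCCCN2C)c(O)c1C(=O)CC(=O)c1ccccc1
F3 | step 4 | [4-methoxy-2,6-bis(methoxymethoxy)phenyl]magnesium bromide | COCOc1cc(OC)cc(OCOC)c1[Mg]Br
F4 | step 4 | (R,E)-N-(5-chloropentylidene)-2-methylpropane-2-sulfinamide | ClCCCC/C=N/[S@](=O)C(C)(C)C
F5 | step 4 | (R)-N-[(1R)-5-chloro-1-[4-methoxy-2,6-bis(methoxymethoxy)phenyl]pentyl]-2-methylpropane-2-sulfinamide | COCOc1cc(OC)cc(OCOC)c1[C@@H](CCCCCl)N[S@](=O)C(C)(C)C
F6 | step 4 | (2R)-2-[4-methoxy-2,6-bis(methoxymethoxy)phenyl]-1-[(R)-tert-butylsulfinyl]piperidine | COCOc1cc(OC)cc(OCOC)c1[C@H]2CCCCN2[S@](=O)C(C)(C)C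
F7 | step 8 | 5-methoxy-2-[(2R)-1-methylpiperidin-2-yl]-4-(trimethylsilyl)benzene-1,3-diol | COc1cc(O)c([C@H]2CCCCN2C)c(O)c1[Si](C)(C)C
F8 | step 8 | 3-methoxy-5-(methoxymethoxy)-6-[(2R)-1-methylpiperidin-2-yl]-2-(trimethylsilyl)phenol | COCOc1cc(OC)c([Si](C)(C)C)c(O)c1[C@H]2CCCCN2C
F9 | step 7 | [6-methoxy-2,4-bis(methoxymethoxy)-3-[(2R)-1-methylpiperidin-2-yl]phenyl]lithium | COCOc1cc(OC)c([Li])c(OCOC)c1[C@H]2CCCCN2C
F10 | step 7 | (2R)-2-[3-iodo-4-methoxy-2,6-bis(methoxymethoxy)phenyl]-1-methylpiperidine | COCOc1cc(OC)c(I)c(OCOC)c1[C@H]2CCCCN2C
F11 | step 5 | 5-methoxy-2-[(2R)-piperidin-2-yl]benzene-1,3-diol | COc1cc(O)c([C@H]2CCCCN2)c(O)c1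
F12 | step 5 | tert-butyl (2R)-2-(2,6-dihydroxy-4-methoxyphenyl)piperidine-1-carboxylate | COc1cc(O)c([C@H]2CCCCN2C(=O)OC(C)(C)C)c(O)c1
A1 | alternative 1 | 3-methoxycyclobut-2-en-1-one | COC1=CC(=O)C1
A2 | alternative 1 | tert-butyl (2R)-2-[2-(triisopropylsilyloxy)ethynyl]piperidine-1-carboxylate | CC(C)(C)OC(=O)N1CCCC[C@@H]1C#CO[Si](C(C)C)(C(C)C)C(C)C
A3 | alternative 1 | tert-butyl (2R)-2-[2-hydroxy-4-methoxy-6-(triisopropylsilyloxy)phenyl]piperidine-1-carboxylate | COc1cc(O)c([C@H]2CCCCN2C(=O)OC(C)(C)C)c(O[Si](C(C)C)(C(C)C)C(C)C)c1
A4 | alternative 2 | (2R)-2-[4-methoxy-2,6-bis(methoxymethoxy)phenyl]-1-[(S)-tert-butylsulfinyl]piperidine | COCOc1cc(OC)cc(OCOC)c1[C@H]2CCCCN2[S@@](=O)C(C)(C)C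
A5 | alternative 3 | tert-butyl (2R)-2-(3-acetyl-2,6-dihydroxy-4-methoxyphenyl)piperidine-1-carboxylate | COc1cc(O)c([C@H]2CCCCN2C(=O)OC(C)(C)C)c(O)c1C(C)=O
A6 | alternative 3 | bromobenzene | Brc1ccccc1
A7 | alternative 3 | carbon monoxide | [C-]#[O+]
A8 | alternative 3 | tert-butyl (2R)-2-(7-hydroxy-5-methoxy-4-oxo-2-phenyl-4H-chromen-8-yl)piperidine-1-carboxylate | COc1cc(O)c([C@H]2CCCCN2C(=O)OC(C)(C)C)c2oc(-c3ccccc3)cc(=O)c12
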